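**Retrosynthetic overview**
- Endgame: the C5 hydroxyl is unmasked last from its 4-methoxybenzyl (PMB) ether, and the C6 acetate goes on one step earlier. Nothing else follows the key step.
- Key disconnection: ring B (the cyclopentanone) is opened at C7–C6 and at C4a–C5. This gives a 4-chloropyridine-3-carbaldehyde that already carries the dienyl chain, and methyl 2-(4-methoxybenzyloxy)acetoacetate. In the forward sense, an enantioselective phase-transfer SNAr and a carbene-catalysed crossed benzoin closure run in one flask.
- Enabling feature: in ring A, C4a is γ to N2 and ortho to the carbon that bears C7, so with chlorine on it it behaves as a vinylogous acid chloride, while C7 as a formyl carbon can be polarity-reversed. The C5–C6 unit is an α-oxy-β-keto ester, nucleophilic at C5 and electrophilic at C6, so both unions are polarity-matched and both oxygens are already in place.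
- The chloro aldehyde comes from 6-bromo-4-chloropyridine-3-carbaldehyde and an (E,E)-dienyl boronate (Suzuki–Miyaura) made from (S)-2-methylbutan-1-ol. The keto ester comes from methyl acetoacetate (diazo transfer, O–H insertion).
- Ring order: ring A (pyridine) is bought; ring B is formed in the key step.

Key step: step 8

Assumption: 6-bromo-4-chloropyridine-3-carbaldehyde is taken as a catalogue compound, and the ammonium salt is used as the enantiomer that leads to (5R); both antipodes are sold.

Step 1
Reactants: 1 (S)-2-methylbutan-1-ol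
Product: 3 ethyl (2E,4S)-2,4-dimethylhex-2-enoate, via (S)-2-methylbutanal 2 (not isolated)
Conditions: TEMPO (10 mol %), PhI(OAc)2 (1.1 equiv), CH2Cl2, 0 °C to rt; then Ph3P=C(CH3)CO2Et (1.5 equiv), same flask, rt
Reagents that add atoms: ethyl 2-(triphenyl-λ5-phosphanylidene)propanoate, CCOC(=O)C(C)=P(c1ccccc1)(c1ccccc1)c1ccccc1
Why: Nitroxyl-catalysed alcohol oxidation followed in the same flask by a Wittig olefination with a stabilised α-branched ylide should give the E-trisubstituted enoate, and the near-neutral medium and immediate capture of the aldehyde keep the purchased stereocentre from epimerising.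

Step 2
Reactants: 3 ethyl (2E,4S)-2,4-dimethylhex-2-enoate
Product: 4 (2E,4S)-2,4-dimethylhex-2-en-1-ol
Conditions: i-Bu2AlH (2.3 equiv), CH2Cl2, −78 to 0 °C
Reagents that add atoms: none
Why: 1,2-Reduction of the conjugated ester by i-Bu2AlH stops at the allylic alcohol and touches neither the alkene geometry nor the stereocentre.

Step 3
Reactants: 4 (2E,4S)-2,4-dimethylhex-2-en-1-ol
Product: 5 (2E,4S)-2,4-dimethylhex-2-enal
Conditions: MnO2 (15 equiv), CH2Cl2, rt
Reagents that add atoms: none
Why: Allylic alcohol oxidation on MnO2 is selective and neutral and leaves the γ-stereocentre and the E-alkene untouched.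

Step 4
Reactants: 5 (2E,4S)-2,4-dimethylhex-2-enal
Product: 6 2-[(1E,3E,5S)-3,5-dimethylhepta-1,3-dien-1-yl]-4,4,5,5-tetramethyl-1,3,2-dioxaborolane
Conditions: CH2(Bpin)2 (1.2 equiv), LiTMP (lithium 2,2,6,6-tetramethylpiperidide, 1.2 equiv), THF, 0 °C; then 5, −78 °C to rt
Reagents that add atoms: 2,2'-methylenebis(4,4,5,5-tetramethyl-1,3,2-dioxaborolane), C(B1OC(C)(C)C(C)(C)O1)B1OC(C)(C)C(C)(C)O1
Why: Boron–Wittig olefination, in which the lithiated geminal bis(boronate) adds to the aldehyde and syn B–O elimination from the less crowded adduct should deliver the E-alkenyl boronate and hence the E,E-diene in one step.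

Step 5
Reactants: 6 2-[(1E,3E,5S)-3,5-dimethylhepta-1,3-dien-1-yl]-4,4,5,5-tetramethyl-1,3,2-dioxaborolane; 7 6-bromo-4-chloropyridine-3-carbaldehyde
Product: 8 4-chloro-6-[(1E,3E,5S)-3,5-dimethylhepta-1,3-dien-1-yl]pyridine-3-carbaldehyde
Conditions: Pd(dppf)Cl2 (4 mol %), K3PO4 (2 equiv), THF/H2O 20:1, 40 °C
Reagents that add atoms: none
Why: Site-selective Suzuki–Miyaura coupling, in which zerovalent palladium inserts into the weaker C–Br bond α to nitrogen well before the C4–Cl bond and the geometry of the alkenyl boronate is retained.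

Step 6
Reactants: 9 methyl acetoacetate
Product: 10 methyl 2-diazo-3-oxobutanoate
Conditions: 4-acetamidobenzenesulfonyl azide (1.1 equiv), Et3N (1.2 equiv), MeCN, 0 °C to rt
Reagents that add atoms: 4-acetamidobenzenesulfonyl azide, CC(=O)Nc1ccc(cc1)S(=O)(=O)N=[N+]=[N-]
Why: Regitz diazo transfer onto the active methylene group is a standard reaction of β-keto esters.

Step 7
Reactants: 10 methyl 2-diazo-3-oxobutanoate
Product: 11 methyl 2-[(4-methoxyphenyl)methoxy]-3-oxobutanoate (racemic, configurationally labile)
Conditions: 4-methoxybenzyl alcohol (1.2 equiv), Rh2(OAc)4 (1 mol %), CH2Cl2, 40 °C, slow addition of 10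
Reagents that add atoms: 4-methoxybenzyl alcohol, COc1ccc(CO)cc1
Why: Rhodium-carbenoid O–H insertion into a primary benzylic alcohol is the established one-step entry to α-alkoxy-β-keto esters, and the new centre is labile, so its configuration is irrelevant.

Step 8
Reactants: 8 4-chloro-6-[(1E,3E,5S)-3,5-dimethylhepta-1,3-dien-1-yl]pyridine-3-carbaldehyde; 11 methyl 2-[(4-methoxyphenyl)methoxy]-3-oxobutanoate
Product: 13 methyl (5R,6S)-3-[(1E,3E,5S)-3,5-dimethylhepta-1,3-dien-1-yl]-6-hydroxy-5-[(4-methoxyphenyl)methoxy]-6-methyl-7-oxo-6,7-dihydro-5H-cyclopenta[c]pyridine-5-carboxylate, via keto aldehyde adduct 12 (not isolated)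
Conditions: 3,4,5-trifluorophenyl-NAS bromide (C2-symmetric homochiral N-spiro bis-binaphthyl ammonium bromide, 5 mol %) in the antipode that leads to the 5R series, powdered K2CO3 (1.2 equiv), toluene, 4 Å MS, Ar, 0 °C to rt until 8 is consumed; then, same flask without work-up, 2-(pentafluorophenyl)-6,7-dihydro-5H-pyrrolo[2,1-c][1,2,4]triazol-2-ium tetrafluoroborate (15 mol %), i-Pr2NEt (30 mol %), rt to 35 °C
Reagents that add atoms: none
Why: Proposed new method: under solid–liquid phase transfer the chiral ammonium enolate of 11 attacks C4 of the pyridine (the later C4a) through carbon, chloride leaves the Meisenheimer adduct, and the keto aldehyde 12 so formed is then closed by the triazolylidene, which converts the formyl carbon into an acyl-anion equivalent (Breslow intermediate) that adds to the adjacent acetyl carbonyl, so that two carbonyl carbons of like polarity are joined. The closest known reaction types are the phase-transfer-catalysed enantioselective SNAr of β-dicarbonyl compounds on activated haloarenes, the phase-transfer alkylation of α-oxygenated β-keto esters, the relay of a conjugate addition of a 1,3-dicarbonyl compound with a carbene-catalysed benzoin closure to α-hydroxycyclopentanones, and the intramolecular crossed aldehyde–ketone benzoin reaction; new is their union on a 4-chloropyridine-3-carbaldehyde, which plays the part of a β-chloro enal. Ring B closes in the 5-exo-trig mode at the ketone carbonyl. C5 is set in the substitution by the C2-symmetric cation, which shields one face of the planar enolate and is its only soluble counter-ion because the azolium salt is withheld until 8 is consumed, and once formed this quaternary centre cannot epimerise. C6 is set by C5: the acetyl group should react from the dipole-minimised conformer with its C=O anti to the C5–O bond and next to the ester, so that the new hydroxyl ends up trans to OPMB and cis to CO2Me and the methyl group lies beside the small ether oxygen. The step needs C- over O-arylation, benzoin closure over six-ring aldol condensation of the methyl ketone with the formyl group, and no 1,4-expulsion of the C5 oxygen from the Breslow intermediate; the soft fully substituted enolate and the single leaving group at the position γ to nitrogen and ortho to the formyl group, the near-stoichiometric carbonate followed by only a weak amine base, and an ether instead of an ester on O5 secure these in turn.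

Step 9
Reactants: 13 methyl (5R,6S)-3-[(1E,3E,5S)-3,5-dimethylhepta-1,3-dien-1-yl]-6-hydroxy-5-[(4-methoxyphenyl)methoxy]-6-methyl-7-oxo-6,7-dihydro-5H-cyclopenta[c]pyridine-5-carboxylate
Product: 14 methyl (5R,6S)-6-acetoxy-3-[(1E,3E,5S)-3,5-dimethylhepta-1,3-dien-1-yl]-5-[(4-methoxyphenyl)methoxy]-6-methyl-7-oxo-6,7-dihydro-5H-cyclopenta[c]pyridine-5-carboxylate
Conditions: Ac2O (5 equiv), DMAP (0.3 equiv), Et3N (6 equiv), CH2Cl2, rt
Reagents that add atoms: acetic anhydride, CC(=O)OC(C)=O
Why: DMAP-catalysed acyl transfer to the only free hydroxyl group; the tertiary α-ketol has no enolisable position and the trans, protected O5 cannot take over the acyl group, so both stereocentres are retained.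

Step 10
Reactants: 14 methyl (5R,6S)-6-acetoxy-3-[(1E,3E,5S)-3,5-dimethylhepta-1,3-dien-1-yl]-5-[(4-methoxyphenyl)methoxy]-6-methyl-7-oxo-6,7-dihydro-5H-cyclopenta[c]pyridine-5-carboxylate
Product: 15 methyl (5R,6S)-6-acetoxy-3-[(1E,3E,5S)-3,5-dimethylhepta-1,3-dien-1-yl]-5-hydroxy-6-methyl-7-oxo-6,7-dihydro-5H-cyclopenta[c]pyridine-5-carboxylate (target)
Conditions: DDQ (1.5 equiv), CH2Cl2/pH 7 phosphate buffer 10:1, 0 °C to rt
Reagents that add atoms: none
Why: Oxidative cleavage of the 4-methoxybenzyl ether by DDQ (hydride abstraction, then hydrolysis of the oxocarbenium ion) is orthogonal to acetate, methyl ester and ketone, the diene is deactivated by conjugation with the acylpyridine, and no stereocentre is touched.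

**Compound list**
1 | (S)-2-methylbutan-1-ol | CC[C@H](C)CO | starting material
2 | (S)-2-methylbutanal | CC[C@H](C)C=O | intermediate
3 | ethyl (2E,4S)-2,4-dimethylhex-2-enoate | CC[C@H](C)/C=C(C)/C(=O)OCC | intermediate
4 | (2E,4S)-2,4-dimethylhex-2-en-1-ol | CC[C@H](C)/C=C(C)/CO | intermediate
5 | (2E,4S)-2,4-dimethylhex-2-enal | CC[C@H](C)/C=C(C)/C=O | intermediate
6 | 2-[(1E,3E,5S)-3,5-dimethylhepta-1,3-dien-1-yl]-4,4,5,5-tetramethyl-1,3,2-dioxaborolane | CC[C@H](C)/C=C(C)/C=C/B1OC(C)(C)C(C)(C)O1 | intermediate
7 | 6-bromo-4-chloropyridine-3-carbaldehyde | O=Cc1cnc(Br)cc1Cl | starting material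
8 | 4-chloro-6-[(1E,3E,5S)-3,5-dimethylhepta-1,3-dien-1-yl]pyridine-3-carbaldehyde | CC[C@H](C)/C=C(C)/C=C/c1cc(Cl)c(C=O)cn1 | intermediate
9 | methyl acetoacetate | CC(=O)CC(=O)OC | starting material
10 | methyl 2-diazo-3-oxobutanoate | CC(=O)C(=[N+]=[N-])C(=O)OC | intermediate
11 | methyl 2-[(4-methoxyphenyl)methoxy]-3-oxobutanoate (racemic, labile centre) | CC(=O)C(OCc1ccc(OC)cc1)C(=O)OC | intermediate
12 | methyl (2R)-2-{2-[(1E,3E,5S)-3,5-dimethylhepta-1,3-dien-1-yl]-5-formylpyridin-4-yl}-2-[(4-methoxyphenyl)methoxy]-3-oxobutanoate | CC[C@H](C)/C=C(C)/C=C/c1cc(c(C=O)cn1)[C@@](OCc1ccc(OC)cc1)(C(C)=O)C(=O)OC | intermediate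
13 | methyl (5R,6S)-3-[(1E,3E,5S)-3,5-dimethylhepta-1,3-dien-1-yl]-6-hydroxy-5-[(4-methoxyphenyl)methoxy]-6-methyl-7-oxo-6,7-dihydro-5H-cyclopenta[c]pyridine-5-carboxylate | CC[C@H](C)/C=C(C)/C=C/c1cc2c(cn1)C(=O)[C@@](C)(O)[C@@]2(OCc1ccc(OC)cc1)C(=O)OC | intermediate
14 | methyl (5R,6S)-6-acetoxy-3-[(1E,3E,5S)-3,5-dimethylhepta-1,3-dien-1-yl]-5-[(4-methoxyphenyl)methoxy]-6-methyl-7-oxo-6,7-dihydro-5H-cyclopenta[c]pyridine-5-carboxylate | CC[C@H](C)/C=C(C)/C=C/c1cc2c(cn1)C(=O)[C@@](C)(OC(C)=O)[C@@]2(OCc1ccc(OC)cc1)C(=O)OC | intermediate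
15 | methyl (5R,6S)-6-acetoxy-3-[(1E,3E,5S)-3,5-dimethylhepta-1,3-dien-1-yl]-5-hydroxy-6-methyl-7-oxo-6,7-dihydro-5H-cyclopenta[c]pyridine-5-carboxylate | CC[C@H](C)/C=C(C)/C=C/c1cc2c(cn1)C(=O)[C@@](C)(OC(C)=O)[C@@]2(O)C(=O)OC | target

**Step count**
- Total step count: 10.
- Longest linear sequence: 8 steps (steps 1–5 and 8–10, from (S)-2-methylbutan-1-ol).

**Steps most likely to fail**

1. Step 8.
   - Risk: the chiral cation may discriminate the enolate faces only weakly at the temperature the substitution needs. A sluggish substitution could also let base-induced aldol condensation of the methyl ketone with the formyl group overtake the relay.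
   - Fallback (known chemistry), from 8 and 11, back at 13: the two bonds are made in two isolated steps, and the stereodifferentiation moves from the cation to the carbene.
   - A classical SNAr of the caesium enolate (Cs2CO3, 1.05 equiv, DMF, rt) should give methyl 2-{2-[(1E,3E,5S)-3,5-dimethylhepta-1,3-dien-1-yl]-5-formylpyridin-4-yl}-2-[(4-methoxyphenyl)methoxy]-3-oxobutanoate F1 as both C2 epimers, which is isolated.
   - An enantiopure aminoindanol-derived N-pentafluorophenyl triazolium tetrafluoroborate with i-Pr2NEt in THF then runs the established asymmetric intramolecular crossed benzoin reaction as a kinetic resolution. The antipode of the catalyst is chosen so that the (2R)-epimer is the matched, faster substrate and closes to 13. The slower (2S)-epimer is removed by chromatography.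

2. Step 5.
   - Risk: hydrolytic loss of the activated C4 chloride under the aqueous base, or erosion of site selectivity through insertion into the C4–Cl bond.
   - Fallback, from 5, back at 8: the boron route is abandoned. Wittig methylenation of 5 (Ph3P=CH2, THF, 0 °C) should give (3E,5S)-3,5-dimethylhepta-1,3-diene F2.
   - F2 is joined to 7 by a water-free Heck alkenylation at its terminal carbon (Pd(OAc)2, P(o-tol)3, Et3N, MeCN, 70 °C), with β-hydride elimination restoring the conjugated E,E-diene of 8.

3. Step 10.
   - Risk: slow hydride abstraction from an ether whose oxygen sits on a strongly electron-poor carbon, with competing oxidation or cycloaddition at the diene.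
   - Fallback, from 7 (with 11 and later 6), back at 15: the order of events is changed so that the oxidant never meets the diene.
   - The conditions of step 8 are applied to 7. Substitution should occur at C4–Cl, ortho to the formyl group, giving methyl (2R)-2-(2-bromo-5-formylpyridin-4-yl)-2-[(4-methoxyphenyl)methoxy]-3-oxobutanoate F3 (not isolated). This then closes to methyl (5R,6S)-3-bromo-6-hydroxy-5-[(4-methoxyphenyl)methoxy]-6-methyl-7-oxo-6,7-dihydro-5H-cyclopenta[c]pyridine-5-carboxylate F4.
   - Acetylation as in step 9 gives methyl (5R,6S)-6-acetoxy-3-bromo-5-[(4-methoxyphenyl)methoxy]-6-methyl-7-oxo-6,7-dihydro-5H-cyclopenta[c]pyridine-5-carboxylate F5.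
   - DDQ as in step 10 gives methyl (5R,6S)-6-acetoxy-3-bromo-5-hydroxy-6-methyl-7-oxo-6,7-dihydro-5H-cyclopenta[c]pyridine-5-carboxylate F6.
   - A final Suzuki–Miyaura coupling of F6 with 6 (Pd(dppf)Cl2, K3PO4, THF/H2O, 40 °C) gives 15.

**Further compounds**
F1 | step 8 | methyl 2-{2-[(1E,3E,5S)-3,5-dimethylhepta-1,3-dien-1-yl]-5-formylpyridin-4-yl}-2-[(4-methoxyphenyl)methoxy]-3-oxobutanoate (both C2 epimers) | CC[C@H](C)/C=C(C)/C=C/c1cc(c(C=O)cn1)C(OCc1ccc(OC)cc1)(C(C)=O)C(=O)OC
F2 | step 5 | (3E,5S)-3,5-dimethylhepta-1,3-diene | CC[C@H](C)/C=C(C)/C=C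
F3 | step 10 | methyl (2R)-2-(2-bromo-5-formylpyridin-4-yl)-2-[(4-methoxyphenyl)methoxy]-3-oxobutanoate | Brc1cc(c(C=O)cn1)[C@@](OCc1ccc(OC)cc1)(C(C)=O)C(=O)OC
F4 | step 10 | methyl (5R,6S)-3-bromo-6-hydroxy-5-[(4-methoxyphenyl)methoxy]-6-methyl-7-oxo-6,7-dihydro-5H-cyclopenta[c]pyridine-5-carboxylate | Brc1cc2c(cn1)C(=O)[C@@](C)(O)[C@@]2(OCc1ccc(OC)cc1)C(=O)OC
F5 | step 10 | methyl (5R,6S)-6-acetoxy-3-bromo-5-[(4-methoxyphenyl)methoxy]-6-methyl-7-oxo-6,7-dihydro-5H-cyclopenta[c]pyridine-5-carboxylate | Brc1cc2c(cn1)C(=O)[C@@](C)(OC(C)=O)[C@@]2(OCc1ccc(OC)cc1)C(=O)OC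
F6 | step 10 | methyl (5R,6S)-6-acetoxy-3-bromo-5-hydroxy-6-methyl-7-oxo-6,7-dihydro-5H-cyclopenta[c]pyridine-5-carboxylate | Brc1cc2c(cn1)C(=O)[C@@](C)(OC(C)=O)[C@@]2(O)C(=O)OC
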